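**Retrosynthetic overview**

1. Target 18 ← desilylation of 17 ← C1'–C2' bond by alkylation of the 2-methyl (lateral) dienolate of silyl ether 7 with the Z-iodide 15.
2. 15 ← (Z)-hexadec-11-en-1-ol 14 ← alkyne 13 from hex-1-yne and 10-bromodecan-1-ol, with the Z geometry set by semi-hydrogenation.
3. 7 ← alcohol 6 ← enantioselective enzymatic C5–H to C5–OH oxidation of 5. The strategy rests on the only stereocenter, C5: a secondary carbinol on a methylene of carbocyclic ring B, allylic to the C4a=C8a enol-ether bond and peri to the C4 carbonyl of pyranone ring A.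
4. 5 ← cyclohexanone enamine 2 + diketene 3. Ring B is bought with cyclohexanone, ring A is annulated onto it in step 2, and no ring is formed afterwards.

Key step: step 3

Remark: read from the SMILES, C5 is S and the side-chain alkene is 12Z. Atoms are numbered as in 4H-chromen-4-one (O1, C2–C4, C4a, C5–C8, C8a) and side-chain carbons as C1'–C17'. The acetal carbon of 9 and 12 is racemic and is removed in step 7.

**Route**

Step 1
Reactants: 1 cyclohexanone
Product: 2 4-(cyclohex-1-en-1-yl)morpholine
Conditions: morpholine, p-TsOH·H2O (cat.), toluene, reflux, Dean–Stark trap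
Reagents that add atoms: morpholine, C1COCCN1
Why: Acid-catalysed condensation of the ketone with the secondary amine under azeotropic removal of water gives the enamine (Stork enamine formation), for which only one double-bond position exists.

Step 2
Reactants: 2 4-(cyclohex-1-en-1-yl)morpholine; 3 diketene
Product: 5 2-methyl-5,6,7,8-tetrahydro-4H-chromen-4-one, via acetoacetyl enamine 4 (not isolated)
Conditions: 3 (1.1 equiv), CH2Cl2, 0 °C → rt; then 2 M HCl (aq), rt → 50 °C
Reagents that add atoms: none
Why: The nucleophilic β-carbon of the enamine opens diketene at its acyl carbon (Stork-type C-acetoacetylation) to give 4, and under acid the enol oxygen of the terminal acetyl group adds to the morpholine-bearing carbon and expels morpholine, closing the 4-pyranone ring A onto ring B, a known route from ketone enamines and diketene to 2-methyl-4-pyranones.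

Step 3
Reactants: 5 2-methyl-5,6,7,8-tetrahydro-4H-chromen-4-one
Product: 6 (5S)-5-hydroxy-2-methyl-5,6,7,8-tetrahydro-4H-chromen-4-one
Conditions: engineered cytochrome P450 BM3 (CYP102A1) variant (haem-iron monooxygenase, cell-free E. coli lysate), O2 (air), NADP+ (cat.), D-glucose (1.5 equiv), glucose dehydrogenase, KPi buffer pH 8.0, 2% DMSO, 25 °C, stopped before full conversion
Reagents that add atoms: dioxygen, O=O
Why: Proposed new method: the tetravalent oxo-iron porphyrin radical cation formed in the haem pocket from O2 and two NADPH-derived electrons abstracts one enantiotopic hydrogen from C5 of 5, giving a radical delocalised over C5–C4a–C8a and stabilised by O1, and hydroxyl rebound from iron to C5 forms the C5–O bond with retention, so no ring is closed. The closest known reaction type is the enantioselective benzylic and allylic hydroxylation of tetralin-, tetralone- and cyclohexenone-type rings by engineered P450 BM3 variants and unspecific peroxygenases, which has not been shown on a fused 4-pyranone. The new stereocenter C5 is controlled by the protein alone: a variant is to be selected from a focused active-site library that binds the flat bicycle with its C4 carbonyl hydrogen-bonded next to the iron, so that only the pro-S hydrogen of C5 reaches the oxo group and the (S)-alcohol should result. The step needs site selectivity for C5 over the equally allylic C8, the unactivated C6 and C7 and the 2-methyl group, discrimination between the two C5 hydrogens, and a stop at the alcohol stage. The substrate contributes only the weakened allylic C5–H bonds and the peri C4 carbonyl as an anchor, while the compact 2-methyl core offers no long chain for competing fatty-acid-type oxidation. Over-oxidation to the 5-ketone is limited by running to partial conversion and recycling 5.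

Step 4
Reactants: 6 (5S)-5-hydroxy-2-methyl-5,6,7,8-tetrahydro-4H-chromen-4-one
Product: 7 (5S)-5-[(tert-butyldimethylsilyl)oxy]-2-methyl-5,6,7,8-tetrahydro-4H-chromen-4-one
Conditions: TBSCl, imidazole, DMAP (cat.), DMF, rt → 40 °C
Reagents that add atoms: tert-butyldimethylsilyl chloride, CC(C)(C)[Si](C)(C)Cl
Why: Imidazole-promoted silylation of the secondary alcohol (silyl ether formation) masks the acidic hydroxyl before the strong base of step 10 and leaves the C5–O bond intact, so the S configuration is kept.

Step 5
Reactants: 8 10-bromodecan-1-ol
Product: 9 2-[(10-bromodecyl)oxy]oxane (racemic at the acetal carbon)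
Conditions: 3,4-dihydro-2H-pyran, PPTS (cat.), CH2Cl2, rt
Reagents that add atoms: 3,4-dihydro-2H-pyran, C1=COCCC1
Why: Acid-catalysed addition of the alcohol to the enol ether (tetrahydropyranyl acetal formation) protects the hydroxyl so that the acetylide of step 6 is not quenched, and the primary bromide is inert to these conditions.

Step 6
Reactants: 9 2-[(10-bromodecyl)oxy]oxane; 10 hex-1-yne
Product: 12 2-(hexadec-11-yn-1-yloxy)oxane, via hex-1-ynyllithium 11 (not isolated)
Conditions: 10, n-BuLi, THF, −78 → 0 °C; then 9, DMPU, 0 °C → rt
Reagents that add atoms: none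
Why: Deprotonation of the terminal alkyne and SN2 alkylation of the lithium acetylide by the primary bromide in the presence of DMPU (acetylide alkylation) forms the C10–C11 bond of the chain, the acetal being stable to organolithium bases.

Step 7
Reactants: 12 2-(hexadec-11-yn-1-yloxy)oxane
Product: 13 hexadec-11-yn-1-ol
Conditions: p-TsOH·H2O (cat.), MeOH, rt
Reagents that add atoms: none
Why: Acid-catalysed transacetalisation to methanol cleaves the tetrahydropyranyl ether without affecting the internal alkyne.

Step 8
Reactants: 13 hexadec-11-yn-1-ol
Product: 14 (Z)-hexadec-11-en-1-ol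
Conditions: H2 (1 atm), Lindlar catalyst (Pd/CaCO3 poisoned with Pb(OAc)2), quinoline, EtOAc, rt, stopped after one equivalent of H2
Reagents that add atoms: none
Why: Syn-addition of one equivalent of hydrogen on the lead-poisoned palladium surface (Lindlar semi-hydrogenation) gives the Z alkene, quinoline suppressing over-reduction and isomerisation.

Step 9
Reactants: 14 (Z)-hexadec-11-en-1-ol
Product: 15 (Z)-1-iodohexadec-11-ene
Conditions: I2, PPh3, imidazole, CH2Cl2, 0 °C → rt, dark
Reagents that add atoms: iodine, [I][I]
Why: Activation of the primary alcohol as its alkoxyphosphonium salt and SN2 displacement by iodide (Appel-type iodination) gives the primary iodide under near-neutral conditions that leave the Z alkene untouched.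

Step 10
Reactants: 7 (5S)-5-[(tert-butyldimethylsilyl)oxy]-2-methyl-5,6,7,8-tetrahydro-4H-chromen-4-one; 15 (Z)-1-iodohexadec-11-ene
Product: 17 (5S)-5-[(tert-butyldimethylsilyl)oxy]-2-[(12Z)-heptadec-12-en-1-yl]-5,6,7,8-tetrahydro-4H-chromen-4-one, via lithium dienolate 16 (not isolated)
Conditions: LDA (1.1 equiv), THF, −78 °C; then 15 (1.3 equiv), DMPU, −78 → −30 °C
Reagents that add atoms: none
Why: LDA removes a proton from the 2-methyl group, the kinetically most accessible vinylogous position of the 4-pyranone, to give the cross-conjugated dienolate 16, which the primary iodide alkylates at the exocyclic γ-carbon (lateral lithiation–alkylation of a 2-methyl-4-pyranone, SN2) with return of the pyranone π-system; the C5 hydrogen is not acidic, so the stereocenter is unaffected.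

Step 11
Reactants: 17 (5S)-5-[(tert-butyldimethylsilyl)oxy]-2-[(12Z)-heptadec-12-en-1-yl]-5,6,7,8-tetrahydro-4H-chromen-4-one
Product: 18 (5S)-2-[(12Z)-heptadec-12-en-1-yl]-5-hydroxy-5,6,7,8-tetrahydro-4H-chromen-4-one
Conditions: TBAF, AcOH (1:1), THF, 0 °C → rt
Reagents that add atoms: none
Why: Fluoride attack at silicon cleaves the Si–O bond (fluoride-mediated desilylation) under acetic acid buffering, which avoids both deprotonation of the pyranone side positions and acid ionisation at C5, so the S carbinol is released unchanged.

**Compound list**

1 | cyclohexanone | O=C1CCCCC1 | starting material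
2 | 4-(cyclohex-1-en-1-yl)morpholine | C1=C(CCCC1)N1CCOCC1 | intermediate
3 | diketene (4-methylideneoxetan-2-one) | C=C1CC(=O)O1 | starting material
4 | 1-[2-(morpholin-4-yl)cyclohex-1-en-1-yl]butane-1,3-dione (acetoacetyl enamine, not isolated) | CC(=O)CC(=O)C1=C(CCCC1)N1CCOCC1 | intermediate
5 | 2-methyl-5,6,7,8-tetrahydro-4H-chromen-4-one | Cc1cc(=O)c2c(o1)CCCC2 | intermediate
6 | (5S)-5-hydroxy-2-methyl-5,6,7,8-tetrahydro-4H-chromen-4-one | Cc1cc(=O)c2c(o1)CCC[C@@H]2O | intermediate
7 | (5S)-5-[(tert-butyldimethylsilyl)oxy]-2-methyl-5,6,7,8-tetrahydro-4H-chromen-4-one | Cc1cc(=O)c2c(o1)CCC[C@@H]2O[Si](C)(C)C(C)(C)C | intermediate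
8 | 10-bromodecan-1-ol | OCCCCCCCCCCBr | starting material
9 | 2-[(10-bromodecyl)oxy]oxane (racemic acetal) | BrCCCCCCCCCCOC1CCCCO1 | intermediate
10 | hex-1-yne | CCCCC#C | starting material
11 | hex-1-ynyllithium (not isolated) | CCCCC#C[Li] | intermediate
12 | 2-(hexadec-11-yn-1-yloxy)oxane (racemic acetal) | CCCCC#CCCCCCCCCCCOC1CCCCO1 | intermediate
13 | hexadec-11-yn-1-ol | CCCCC#CCCCCCCCCCCO | intermediate
14 | (Z)-hexadec-11-en-1-ol | CCCC/C=C\CCCCCCCCCCO | intermediate
15 | (Z)-1-iodohexadec-11-ene | CCCC/C=C\CCCCCCCCCCI | intermediate
16 | lithium (5S)-5-[(tert-butyldimethylsilyl)oxy]-2-methylidene-5,6,7,8-tetrahydro-2H-chromen-4-olate (not isolated) | C=C1C=C(O[Li])C2=C(O1)CCC[C@@H]2O[Si](C)(C)C(C)(C)C | intermediate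
17 | (5S)-5-[(tert-butyldimethylsilyl)oxy]-2-[(12Z)-heptadec-12-en-1-yl]-5,6,7,8-tetrahydro-4H-chromen-4-one | CCCC/C=C\CCCCCCCCCCCc1cc(=O)c2c(o1)CCC[C@@H]2O[Si](C)(C)C(C)(C)C | intermediate
18 | (5S)-2-[(12Z)-heptadec-12-en-1-yl]-5-hydroxy-5,6,7,8-tetrahydro-4H-chromen-4-one | CCCC/C=C\CCCCCCCCCCCc1cc(=O)c2c(o1)CCC[C@@H]2O | target

**Step count**

Total steps: 11. Longest linear sequence: 7 steps (steps 5–11, from 10-bromodecan-1-ol 8); the pyranone branch from cyclohexanone 1 to the target is 6 steps (steps 1–4, 10, 11).

**Steps most likely to fail**

Step 3 (key step, proposed new method). The risk is oxygen transfer to the wrong site (C8, C6, C7 or the 2-methyl group) or to the wrong enantiotopic C5 hydrogen, further oxidation of the alcohol to the ketone, or too little turnover for preparative use. The fallback uses known chemistry and sets out from diketene 3. Base-catalysed C-acetoacetylation of commercial cyclohexane-1,3-dione (O=C1CCCC(=O)C1) by 3 (Et3N, DMAP cat., CH2Cl2, 0 °C → rt; DMAP also drives O-to-C acyl migration of any enol ester) should give 2-(3-oxobutanoyl)cyclohexane-1,3-dione F1. Acid cyclodehydration (conc. H2SO4, 0 °C → rt), the same pyranone annulation known for open-chain 1,3-diketones with diketene, should give 2-methyl-7,8-dihydro-4H-chromene-4,5(6H)-dione F2. Noyori-type asymmetric transfer hydrogenation of the C5 ketone of F2 with RuCl(p-cymene)[(S,S)-TsDPEN] in HCO2H/Et3N should then give the S alcohol, by analogy with 1-tetralone and 4-chromanone; the C4 pyranone carbonyl is a doubly vinylogous ester and should not be reduced. The enantiomeric ligand is used if the sense of induction turns out reversed. The route is rejoined at 6.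

Step 10. The risk is slow SN2 capture of the delocalised dienolate by an unactivated primary iodide. This gives time for proton transfer to move the anion to C8 or onto the product (double alkylation), and metalation at C8 could also trigger β-elimination of the C5 silyloxy group. The fallback replaces the alkyl halide by an aldehyde and sets out from 14 and 7. Dess–Martin oxidation of 14 (NaHCO3, CH2Cl2) gives (Z)-hexadec-11-enal F3. The dienolate 16, made from 7 as in step 10, should add to F3 within minutes at −78 °C (vinylogous aldol) to give (5S)-5-[(tert-butyldimethylsilyl)oxy]-2-[(12Z)-2-hydroxyheptadec-12-en-1-yl]-5,6,7,8-tetrahydro-4H-chromen-4-one F4 as a mixture of C2' epimers. Treatment with PhOC(S)Cl, pyridine and DMAP in CH2Cl2 converts F4 into its O-phenyl thionocarbonate F5. Barton–McCombie deoxygenation (Bu3SnH, AIBN, toluene, 80 °C, short reaction time to spare the Z alkene) removes the C2' oxygen and rejoins the route at 17.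

Step 2. The risk is consumption of diketene by polymerisation or by the morpholine that is set free, over-acylation of the enamine, or incomplete ring closure of 4. The fallback builds the triketone stepwise and sets out from enamine 2. Stork acylation of 2 with acetic anhydride and hydrolytic work-up gives 2-acetylcyclohexan-1-one F6. Its dianion (LDA, 2.2 equiv, THF, 0 °C) is acylated at the terminal methyl group by N-methoxy-N-methylacetamide to give the 1,3,5-triketone 1-(2-oxocyclohexyl)butane-1,3-dione F7. Cyclodehydration of F7 in conc. H2SO4 (0 °C → rt) can give only one 4-pyranone, and the route is rejoined at 5.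

**Further compounds**

F1 | step 3 | 2-(3-oxobutanoyl)cyclohexane-1,3-dione | CC(=O)CC(=O)C1C(=O)CCCC1=O
F2 | step 3 | 2-methyl-7,8-dihydro-4H-chromene-4,5(6H)-dione | Cc1cc(=O)c2c(o1)CCCC2=O
F3 | step 10 | (Z)-hexadec-11-enal | CCCC/C=C\CCCCCCCCCC=O
F4 | step 10 | (5S)-5-[(tert-butyldimethylsilyl)oxy]-2-[(12Z)-2-hydroxyheptadec-12-en-1-yl]-5,6,7,8-tetrahydro-4H-chromen-4-one (C2' epimers) | CCCC/C=C\CCCCCCCCCC(O)Cc1cc(=O)c2c(o1)CCC[C@@H]2O[Si](C)(C)C(C)(C)C
F5 | step 10 | O-phenyl thionocarbonate of F4 at C2' | CCCC/C=C\CCCCCCCCCC(OC(=S)Oc1ccccc1)Cc1cc(=O)c2c(o1)CCC[C@@H]2O[Si](C)(C)C(C)(C)C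
F6 | step 2 | 2-acetylcyclohexan-1-one | CC(=O)C1CCCCC1=O
F7 | step 2 | 1-(2-oxocyclohexyl)butane-1,3-dione | CC(=O)CC(=O)C1CCCCC1=O
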